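## Retrosynthetic overview

1. The oxane-2,4-dione ring is made last: C-acylation of a cis-fused C7-O/C8 γ-lactone at C3' with (S)-β-butyrolactone, then translactonisation, which frees the 7-OH.
2. Before that, C9=C10 comes from a vinylogous aldol condensation of the C3-methyl with (2E,4S)-2,4-dimethylhex-2-enal, and C5–Cl from NCS.
3. Key disconnection C7–C8: an NHC-bound homoenolate (C8, the β-carbon of an enal) adds to the C7 carbonyl of a tethered 1,2-dione, closing ring A and the γ-lactone together and setting C7 and C8.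
4. The enal–dione precursor comes from allomaltol triflate by Suzuki coupling (enal acetal) and enolate addition/dehydration at the pyrone carbonyl (dione arm).
5. Ring order: ring B (pyran, bought as allomaltol), then ring A plus γ-lactone (key step), then the oxanedione ring (last step).

Locants: isochromene numbering (O2, C1–C8a) for the core, C9–C15 for the side chain, primed locants for the oxanedione ring.
Assumption: C3' lies between two carbonyls and equilibrates through the enol; the drawn (3'R) keto form is taken as the thermodynamic one.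
Assumption: the (5aS,10bR) precatalyst is taken to give the (7S,8S) sense; if it gives the opposite sense, its commercial antipode is used.

## Route

Step 1
Reactants: 1 (S)-2-methylbutan-1-ol; 2 2-(triphenylphosphoranylidene)propanal
Product: 4 (2E,4S)-2,4-dimethylhex-2-enal, via (S)-2-methylbutanal 3 (not isolated)
Conditions: TEMPO (10 mol %), PhI(OAc)2 (1.1 equiv), CH2Cl2, rt; then 2 (1.3 equiv), 40 °C
Reagents that add atoms: none
Why: The base-free TEMPO/PhI(OAc)2 oxidation gives the α-chiral aldehyde without enolisation, and the in-situ Wittig olefination with the stabilised formyl ylide gives the (E)-enal, the C13 stereocentre coming unchanged from the chiral pool.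

Step 2
Reactants: 5 allomaltol (5-hydroxy-2-methyl-4H-pyran-4-one)
Product: 6 6-methyl-4-oxo-4H-pyran-3-yl trifluoromethanesulfonate
Conditions: Tf2O (1.1 equiv), pyridine, CH2Cl2, −10 °C → rt
Reagents that add atoms: trifluoromethanesulfonic anhydride, O=S(=O)(OS(=O)(=O)C(F)(F)F)C(F)(F)F
Why: O-Triflation of the enolic 3-hydroxy-γ-pyrone gives a pseudo-aryl triflate that serves as the cross-coupling handle at the future C8a.

Step 3
Reactants: 6 6-methyl-4-oxo-4H-pyran-3-yl trifluoromethanesulfonate; 7 2-[(1E)-3,3-diethoxyprop-1-en-1-yl]-4,4,5,5-tetramethyl-1,3,2-dioxaborolane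
Product: 8 5-[(1E)-3,3-diethoxyprop-1-en-1-yl]-2-methyl-4H-pyran-4-one
Conditions: Pd(PPh3)4 (5 mol %), K3PO4 (3 equiv), 1,4-dioxane/H2O 10:1, 70 °C
Reagents that add atoms: none
Why: Suzuki–Miyaura coupling of the pyrone triflate with the (E)-alkenylboronate proceeds with retention of alkene geometry and installs C8–C3'–C2' as a base-stable enal acetal.

Step 4
Reactants: 8 5-[(1E)-3,3-diethoxyprop-1-en-1-yl]-2-methyl-4H-pyran-4-one; 9 3,3-dimethoxybutan-2-one
Product: 12 1-{6-methyl-3-[(1E)-3-oxoprop-1-en-1-yl]-4H-pyran-4-ylidene}butane-2,3-dione, via pyranol adduct 10 (not isolated), via bis-acetal pyranylidene 11 (not isolated)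
Conditions: 9 (1.3 equiv), LiN(iPr)2 (LDA, 1.3 equiv), THF, −78 °C; CeCl3 (1.4 equiv); then 8, −78 → −40 °C; then 3 M aq HCl, THF, 0 °C → rt
Reagents that add atoms: water, O
Why: Aldol-type 1,2-addition of the cerium enolate (organocerium conditions suppress conjugate addition and proton transfer) to the γ-pyrone carbonyl is followed by acid-driven dehydration through the 4-(2-oxoalkyl)pyrylium ion to the push–pull 4H-pyran-4-ylidene ketone, as in the organometallic-addition/pyrylium route from γ-pyrones, and the same acid hydrolyses both acetals.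

Step 5
Reactants: 12 1-{6-methyl-3-[(1E)-3-oxoprop-1-en-1-yl]-4H-pyran-4-ylidene}butane-2,3-dione
Product: 13 (6aS,9aS)-3,6a-dimethyl-9,9a-dihydro-6H-furo[2,3-h]isochromene-6,8(6aH)-dione
Conditions: (5aS,10bR)-2-mesityl-5a,10b-dihydro-4H,6H-indeno[2,1-b][1,2,4]triazolo[4,3-d][1,4]oxazin-2-ium chloride (10 mol %), DBU (10 mol %), LiCl (1 equiv), THF (0.02 M), rt
Reagents that add atoms: none
Why: Proposed new method: the N-mesityl triazolylidene adds to the enal to give a Breslow intermediate whose β-carbon C8 is nucleophilic (homoenolate) and attacks the more electrophilic, Li-chelated C7 carbonyl of the tethered 1,2-dione in a 6-exo closure of ring A, after which the C7 alkoxide acylates the acyl azolium and releases the carbene, so that only the cis-fused lactone (7-O and C3' syn) can turn over while the chiral carbene selects the homoenolate face and sets C7 and C8 as S,S; the closest known reaction types are the NHC-catalysed homoenolate [3+2] annulation of enals with ketones and 1,2-diones to γ-butyrolactones and its intramolecular enal–ketone lactonisation variant.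

Step 6
Reactants: 13 (6aS,9aS)-3,6a-dimethyl-9,9a-dihydro-6H-furo[2,3-h]isochromene-6,8(6aH)-dione
Product: 14 (6aS,9aS)-5-chloro-3,6a-dimethyl-9,9a-dihydro-6H-furo[2,3-h]isochromene-6,8(6aH)-dione
Conditions: NCS (1.05 equiv), CH2Cl2, 0 °C → rt
Reagents that add atoms: N-chlorosuccinimide, O=C1CCC(=O)N1Cl
Why: Electrophilic chlorination occurs at C5, the α-carbon of the doubly vinylogous ester, through an aromatic pyrylium σ-complex (the site halogenated in azaphilones), and is done before the diene and the enolisable oxanedione are present.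

Step 7
Reactants: 14 (6aS,9aS)-5-chloro-3,6a-dimethyl-9,9a-dihydro-6H-furo[2,3-h]isochromene-6,8(6aH)-dione; 4 (2E,4S)-2,4-dimethylhex-2-enal
Product: 17 (6aS,9aS)-5-chloro-3-[(1E,3E,5S)-3,5-dimethylhepta-1,3-dien-1-yl]-6a-methyl-9,9a-dihydro-6H-furo[2,3-h]isochromene-6,8(6aH)-dione, via aldol adduct 15 (not isolated), via mesylate 16 (not isolated)
Conditions: LiN(SiMe3)2 (LiHMDS, 1.05 equiv), THF, −78 °C; 4 (1.2 equiv), −78 °C; MsCl (1.3 equiv), −78 → 0 °C; DBU (2 equiv), 0 °C → rt
Reagents that add atoms: none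
Why: The C3-methyl is the most acidic C–H (trienolate through to the C6 ketone, as for γ-pyrone 2-methyl groups), so a lateral vinylogous aldol addition to the aldehyde followed by mesylation and E1cB elimination gives the conjugated (E,E)-diene without touching C13.

Step 8
Reactants: 17 (6aS,9aS)-5-chloro-3-[(1E,3E,5S)-3,5-dimethylhepta-1,3-dien-1-yl]-6a-methyl-9,9a-dihydro-6H-furo[2,3-h]isochromene-6,8(6aH)-dione; 18 (S)-4-methyloxetan-2-one ((S)-β-butyrolactone)
Product: 20 (7S,8S)-5-chloro-3-[(1E,3E,5S)-3,5-dimethylhepta-1,3-dien-1-yl]-7-hydroxy-7-methyl-8-[(3R,6S)-6-methyl-2,4-dioxooxan-3-yl]-7,8-dihydro-6H-isochromen-6-one, via acyl lactone 19 (not isolated)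
Conditions: LiN(iPr)2 (LDA, 1.05 equiv), THF, −78 °C; 18 (1.3 equiv), −78 → −30 °C; then MeOH, K2CO3 (20 mol %), 0 °C → rt; 1 M HCl work-up
Reagents that add atoms: none
Why: The kinetic lactone enolate undergoes Claisen-type C-acylation at the acyl carbon of the β-lactone (acyl–oxygen cleavage, C6' untouched), and base-catalysed translactonisation of the released (S)-secondary alcohol onto C2' then gives the six-membered β-keto lactone, driven by its stabilised enolate and relief of the strained fused γ-lactone, which frees the 7-OH with C7 and C8 unchanged and lets C3' settle under thermodynamic control.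

## Compound list

1 | (S)-2-methylbutan-1-ol | CC[C@H](C)CO | starting material
2 | 2-(triphenylphosphoranylidene)propanal | CC(C=O)=P(c1ccccc1)(c1ccccc1)c1ccccc1 | starting material
3 | (S)-2-methylbutanal | CC[C@H](C)C=O | intermediate
4 | (2E,4S)-2,4-dimethylhex-2-enal | CC[C@H](C)/C=C(C)/C=O | intermediate
5 | allomaltol (5-hydroxy-2-methyl-4H-pyran-4-one) | CC1=CC(=O)C(O)=CO1 | starting material
6 | 6-methyl-4-oxo-4H-pyran-3-yl trifluoromethanesulfonate | CC1=CC(=O)C(OS(=O)(=O)C(F)(F)F)=CO1 | intermediate
7 | 2-[(1E)-3,3-diethoxyprop-1-en-1-yl]-4,4,5,5-tetramethyl-1,3,2-dioxaborolane | CCOC(OCC)/C=C/B1OC(C)(C)C(C)(C)O1 | starting material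
8 | 5-[(1E)-3,3-diethoxyprop-1-en-1-yl]-2-methyl-4H-pyran-4-one | CCOC(OCC)/C=C/C1=COC(C)=CC1=O | intermediate
9 | 3,3-dimethoxybutan-2-one | CC(=O)C(C)(OC)OC | starting material
10 | 1-{3-[(1E)-3,3-diethoxyprop-1-en-1-yl]-4-hydroxy-6-methyl-4H-pyran-4-yl}-3,3-dimethoxybutan-2-one (racemic carbinol) | CCOC(OCC)/C=C/C1=COC(C)=CC1(O)CC(=O)C(C)(OC)OC | intermediate
11 | 1-{3-[(1E)-3,3-diethoxyprop-1-en-1-yl]-6-methyl-4H-pyran-4-ylidene}-3,3-dimethoxybutan-2-one | CCOC(OCC)/C=C/C1=COC(C)=CC1=CC(=O)C(C)(OC)OC | intermediate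
12 | 1-{6-methyl-3-[(1E)-3-oxoprop-1-en-1-yl]-4H-pyran-4-ylidene}butane-2,3-dione (exocyclic push–pull alkene configurationally labile) | CC(=O)C(=O)C=C1C=C(C)OC=C1/C=C/C=O | intermediate
13 | (6aS,9aS)-3,6a-dimethyl-9,9a-dihydro-6H-furo[2,3-h]isochromene-6,8(6aH)-dione (C6a = C7, C9a = C8, cis-fused γ-lactone) | CC1=CC2=CC(=O)[C@@]3(C)OC(=O)C[C@H]3C2=CO1 | intermediate
14 | (6aS,9aS)-5-chloro-3,6a-dimethyl-9,9a-dihydro-6H-furo[2,3-h]isochromene-6,8(6aH)-dione | CC1=CC2=C(Cl)C(=O)[C@@]3(C)OC(=O)C[C@H]3C2=CO1 | intermediate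
15 | (6aS,9aS)-5-chloro-3-[(3E,5S)-2-hydroxy-3,5-dimethylhept-3-en-1-yl]-6a-methyl-9,9a-dihydro-6H-furo[2,3-h]isochromene-6,8(6aH)-dione (carbinol epimers, formed as lithium alkoxide) | CC[C@H](C)/C=C(\C)C(O)CC1=CC2=C(Cl)C(=O)[C@@]3(C)OC(=O)C[C@H]3C2=CO1 | intermediate
16 | methanesulfonate of 15 at the side-chain carbinol | CC[C@H](C)/C=C(\C)C(OS(C)(=O)=O)CC1=CC2=C(Cl)C(=O)[C@@]3(C)OC(=O)C[C@H]3C2=CO1 | intermediate
17 | (6aS,9aS)-5-chloro-3-[(1E,3E,5S)-3,5-dimethylhepta-1,3-dien-1-yl]-6a-methyl-9,9a-dihydro-6H-furo[2,3-h]isochromene-6,8(6aH)-dione | CC[C@H](C)/C=C(C)/C=C/C1=CC2=C(Cl)C(=O)[C@@]3(C)OC(=O)C[C@H]3C2=CO1 | intermediate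
18 | (S)-4-methyloxetan-2-one ((S)-β-butyrolactone) | C[C@H]1CC(=O)O1 | starting material
19 | (6aS,9aS)-5-chloro-3-[(1E,3E,5S)-3,5-dimethylhepta-1,3-dien-1-yl]-9-[(3S)-3-hydroxybutanoyl]-6a-methyl-9,9a-dihydro-6H-furo[2,3-h]isochromene-6,8(6aH)-dione (C9 epimers/enolate) | CC[C@H](C)/C=C(C)/C=C/C1=CC2=C(Cl)C(=O)[C@@]3(C)OC(=O)C(C(=O)C[C@H](C)O)[C@H]3C2=CO1 | intermediate
20 | (7S,8S)-5-chloro-3-[(1E,3E,5S)-3,5-dimethylhepta-1,3-dien-1-yl]-7-hydroxy-7-methyl-8-[(3R,6S)-6-methyl-2,4-dioxooxan-3-yl]-7,8-dihydro-6H-isochromen-6-one (CNP0584120.1) | CC[C@H](C)/C=C(C)/C=C/C1=CC2=C(Cl)C(=O)[C@@](C)(O)[C@@H]([C@@H]3C(=O)C[C@H](C)OC3=O)C2=CO1 | target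

## Step count and risks

Total step count: 8. Longest linear sequence: 7 (Steps 2–8, from allomaltol); Step 1 is a one-step side branch.

The three steps most likely to fail are Step 5, Step 4 and Step 8.

Step 5 is the least precedented step. The enal is a push–pull (vinylogous formate) aldehyde, so the Breslow intermediate may form slowly. The homoenolate may be protonated or react at the wrong dione carbonyl. The sense and level of enantioselection are unknown. The fallback sets out from 12 and comes back at 13, and replaces the carbene homoenolate by a ketyl. Pinnick oxidation of 12 (NaClO2, NaH2PO4, 2-methyl-2-butene, tBuOH/H2O) gives the acrylic acid F1, and TMSCHN2 in toluene/MeOH gives the methyl acrylate F2. SmI2 (2.2 equiv, THF, tBuOH, −78 °C; divalent samarium) then reduces the 1,2-dione to its ketyl, which adds through C7 to the acrylate β-carbon C8, and the samarium alkoxide lactonises with loss of methanol. This gives the cis-fused lactone as a racemate, that is 13 together with the mirror-image lactone F3, which is removed by chromatography on a chiral stationary phase (or later, as a diastereomer, at the stage of 17).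

Step 4 may fail because the cerium enolate can add in a conjugate manner at C1, or be quenched by the acidic C3-methyl, instead of adding to the deactivated γ-pyrone carbonyl. The fallback sets out from 8 and comes back at 11 (which then goes through the acid treatment of Step 4), and turns the pyrone into the electrophile of an addition–elimination. MeOTf in CH2Cl2 O-methylates 8 to the 4-methoxypyrylium triflate F4. The silyl enol ether F5 (made from 9 with TMSOTf and Et3N) is added with 2,6-di-tert-butylpyridine at −40 °C. It attacks the pyrylium carbon bearing the methoxy group, and loss of methanol and of the silyl group gives 11.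

Step 8 may fail because the lactone enolate can attack the β-lactone at its alkyl carbon, proton transfer to the vinylogously acidic C13–H can erode the side-chain stereocentre, and the translactonisation may stall. The fallback sets out from 17 and comes back at 20, and inverts the order of bond formation (ester exchange first, C–C bond second). The sodium alkoxide of commercial ethyl (S)-3-hydroxybutanoate (NaH, THF, 0 °C) opens the strained γ-lactone by transesterification to the hydroxy diester F6. LiN(SiMe3)2 (2.2 equiv, THF, −78 → 0 °C) then effects a Dieckmann condensation of the C3' enolate onto the ethyl ester, expelling ethanol and giving 20 after acidic work-up.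

## Further compounds

F1 | step 5 | (2E)-3-[4-(2,3-dioxobutylidene)-6-methyl-4H-pyran-3-yl]prop-2-enoic acid | CC(=O)C(=O)C=C1C=C(C)OC=C1/C=C/C(=O)O
F2 | step 5 | methyl (2E)-3-[4-(2,3-dioxobutylidene)-6-methyl-4H-pyran-3-yl]prop-2-enoate | CC(=O)C(=O)C=C1C=C(C)OC=C1/C=C/C(=O)OC
F3 | step 5 | (6aR,9aR)-3,6a-dimethyl-9,9a-dihydro-6H-furo[2,3-h]isochromene-6,8(6aH)-dione | CC1=CC2=CC(=O)[C@]3(C)OC(=O)C[C@@H]3C2=CO1
F4 | step 4 | 3-[(1E)-3,3-diethoxyprop-1-en-1-yl]-4-methoxy-6-methylpyrylium trifluoromethanesulfonate | CCOC(OCC)/C=C/c1c[o+]c(C)cc1OC.[O-]S(=O)(=O)C(F)(F)F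
F5 | step 4 | 3,3-dimethoxy-2-[(trimethylsilyl)oxy]but-1-ene | C=C(O[Si](C)(C)C)C(C)(OC)OC
F6 | step 8 | ethyl (3S)-3-({[(7S,8S)-5-chloro-3-[(1E,3E,5S)-3,5-dimethylhepta-1,3-dien-1-yl]-7-hydroxy-7-methyl-6-oxo-7,8-dihydro-6H-isochromen-8-yl]acetyl}oxy)butanoate | CC[C@H](C)/C=C(C)/C=C/C1=CC2=C(Cl)C(=O)[C@@](C)(O)[C@@H](CC(=O)O[C@@H](C)CC(=O)OCC)C2=CO1
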